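The lavandulyl chain is cut between its benzylic carbon C1'' and the stereocentre C2''. C2'' is allylic to the isopropenyl C3''=CH2 bond, so it is the γ-carbon of a linear, achiral (E)-2,6-dimethylhepta-2,5-dienylboronate. C1'' sits on C8 of ring A, ortho to O7, so it can enter as an aldehyde whose oxygen is erased later through an o-quinone methide. One chiral-phosphoric-acid-catalysed allylboration of Boc-protected 8-formyl-5-O-methylmorin joins both halves, sets C2'' in a closed chair and unveils the isopropenyl group by allylic transposition. The precursor pair is thus a flat flavonol aldehyde made from morin and a primary dienylboronate.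

Key step: step 8

Remark: flavonoid numbering is used (ring A = C5–C8, ring C = O1–C4, ring B primed, side chain C1'', C2'', ...). The sense of induction of TRIP is taken from its behaviour with simple aromatic aldehydes ((S)-acid, Si face), and the antipodal acid is used if the first run shows the opposite.

Step 1
Reactants: 1 morin
Product: 2 3,7,2',4'-tetra-O-benzylmorin
Conditions: BnBr (4.2 equiv), K2CO3, DMF, rt to 40 °C
Reagents that add atoms: benzyl bromide, BrCc1ccccc1
Why: Williamson ether synthesis alkylates the four free OH groups, while the 5-OH, locked in a hydrogen bond to the C4 carbonyl, is the least acidic and least nucleophilic one and should stay free at this stoichiometry.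

Step 2
Reactants: 2 3,7,2',4'-tetra-O-benzylmorin
Product: 3 3,7,2',4'-tetra-O-benzyl-5-O-methylmorin
Conditions: MeI (5 equiv), K2CO3, DMF, 50 °C
Reagents that add atoms: iodomethane, CI
Why: Williamson methylation under more forcing conditions reaches the only OH left, the chelated 5-OH, and so fixes the 5-OMe group of the target.

Step 3
Reactants: 3 3,7,2',4'-tetra-O-benzyl-5-O-methylmorin
Product: 4 5-O-methylmorin
Conditions: H2 (1 atm), 10% Pd/C, THF–MeOH, rt
Reagents that add atoms: none
Why: Catalytic hydrogenolysis cleaves the four O-benzyl groups while the aryl methyl ether and the tetrasubstituted C2=C3 bond of the chromone are inert, and it is placed before any side-chain alkene exists.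

Step 4
Reactants: 4 5-O-methylmorin
Product: 5 8-formyl-5-O-methylmorin
Conditions: hexamethylenetetramine (3 equiv), AcOH, 100 °C; then 3 M HCl, 70 °C
Reagents that add atoms: hexamethylenetetramine, C1N2CN3CN1CN(C2)C3; water, O
Why: Duff formylation (aminomethylation by the iminium ion from hexamine, hydride shift, hydrolysis) should strike ring A, the only phloroglucinol-type ring, ortho to the 7-OH at C8, the usual site in 7-hydroxychromones, because C6 is flanked by the 5-OMe group and the resorcinol-type ring B is far less nucleophilic.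

Step 5
Reactants: 5 8-formyl-5-O-methylmorin
Product: 6 8-formyl-5-O-methylmorin 3,7,2',4'-tetrakis(tert-butyl carbonate)
Conditions: Boc2O (6 equiv), DMAP (20 mol %), i-Pr2NEt, THF, 0 °C to rt
Reagents that add atoms: di-tert-butyl dicarbonate, CC(C)(C)OC(=O)OC(=O)OC(C)(C)C
Why: DMAP-catalysed O-acylation turns all four OH groups into tert-butyl carbonates, which makes the aldehyde soluble in toluene and more electrophilic and places at O7 the group that later leaves together with the C1'' oxygen.

Step 6
Reactants: 7 propargyl alcohol; 8 prenyl chloride (1-chloro-3-methylbut-2-ene)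
Product: 10 (2E)-2,6-dimethylhepta-2,5-dien-1-ol, via alkenylalane 9 (not isolated)
Conditions: Me3Al (3 equiv), Cp2ZrCl2 (25 mol %), CH2Cl2, 0 °C to rt; then 8, Pd(PPh3)4 (5 mol %), THF, rt; aq. Rochelle salt
Reagents that add atoms: trimethylaluminium, C[Al](C)C
Why: Negishi zirconium-catalysed methylalumination adds Me and Al syn across the alkyne with Al at the terminus, and the palladium-catalysed alkenyl–allyl coupling of the alane at the primary carbon of prenyl chloride keeps both alkene geometries, so the E-trisubstituted 1,4-diene should result.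

Step 7
Reactants: 10 (2E)-2,6-dimethylhepta-2,5-dien-1-ol
Product: 11 (2E)-2,6-dimethylhepta-2,5-dien-1-ylboronic acid pinacol ester
Conditions: B2pin2 (1.2 equiv), [Pd(MeCN)4](BF4)2 (5 mol %), DMSO–MeOH, rt to 40 °C
Reagents that add atoms: bis(pinacolato)diboron, CC1(C)OB(OC1(C)C)B1OC(C)(C)C(C)(C)O1
Why: Palladium-catalysed borylation of an allylic alcohol through an η3-allyl complex delivers boron to the unsubstituted allyl terminus and should keep the chain trans to the CH2B group.

Step 8
Reactants: 6 8-formyl-5-O-methylmorin 3,7,2',4'-tetrakis(tert-butyl carbonate); 11 (2E)-2,6-dimethylhepta-2,5-dien-1-ylboronic acid pinacol ester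
Product: 13 (1''S,2''S)-1''-hydroxy-methylkushenol C 3,7,2',4'-tetrakis(tert-butyl carbonate), via borate ester 12 (not isolated)
Conditions: 11 (1.5 equiv), (S)-TRIP (10 mol %), 4 Å MS, toluene, −30 °C to 0 °C; then pH 7 buffer
Reagents that add atoms: none
Why: Type-I allylboration: the phosphoric acid hydrogen-bonds a pinacol oxygen of 11 (raising the Lewis acidity of boron) while its P=O contacts the formyl C–H of 6, boron binds the aldehyde oxygen, and C2'' (the γ-carbon of the allyl unit) attacks C1'' through a closed six-membered chair with allylic transposition, so the C3''=CH2 isopropenyl bond appears as the C1''–C2'' bond forms. The closest known reaction type is the TRIP-catalysed crotylboration of aromatic aldehydes with pinacol crotylboronates. No ring of the product is closed; the only ring is the transient B–O–C1''–C2''–C3''–CH2 chair. C1'' is set by the catalyst, which exposes the Si face of the aldehyde (S), and C2'' is set relative to it by the E geometry of 11, which places the prenyl CH2 equatorial and gives the anti (1''S,2''S) isomer, whose C2'' has the spatial arrangement of (2''R) in the target (the descriptor changes only because C1'' later loses its oxygen). The step needs chemoselectivity for the aldehyde over the chromone C4=O and the four carbonates, which a neutral pinacol allylboronate provides, and γ-regioselectivity, which the cyclic transition state enforces. Any Z-11 ends up as the syn diastereomer and is removed by chromatography here, before the C1'' stereocentre is erased.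

Step 9
Reactants: 13 (1''S,2''S)-1''-hydroxy-methylkushenol C 3,7,2',4'-tetrakis(tert-butyl carbonate)
Product: 17 methylkushenol C, via benzylic carbonate 14 (not isolated), via o-quinone methide 15 (not isolated), via tris-carbonate 16 (not isolated)
Conditions: NaBH4 (6 equiv), THF–H2O (10:1), 0 °C to rt; then K2CO3, MeOH, rt, argon; aq. citric acid
Reagents that add atoms: none
Why: A base-induced 1,5-O-to-O carbonate shift, loss of tert-butyl carbonate to the o-quinone methide and 1,4-addition of hydride (the known carbonate/borohydride reduction of o-acylphenols to o-alkylphenols) erase the C1'' oxygen without touching C2'', and carbonate-catalysed methanolysis then frees the three remaining OH groups under non-acidic conditions that leave both alkenes and the 5-OMe group alone.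

Compound list
1 | morin | O=c1c(O)c(-c2ccc(O)cc2O)oc2cc(O)cc(O)c12 | starting material
2 | 3,7-bis(benzyloxy)-2-[2,4-bis(benzyloxy)phenyl]-5-hydroxy-4H-chromen-4-one (3,7,2',4'-tetra-O-benzylmorin) | O=c1c(OCc2ccccc2)c(-c2ccc(OCc3ccccc3)cc2OCc2ccccc2)oc2cc(OCc3ccccc3)cc(O)c12 | intermediate
3 | 3,7-bis(benzyloxy)-2-[2,4-bis(benzyloxy)phenyl]-5-methoxy-4H-chromen-4-one | O=c1c(OCc2ccccc2)c(-c2ccc(OCc3ccccc3)cc2OCc2ccccc2)oc2cc(OCc3ccccc3)cc(OC)c12 | intermediate
4 | 3,7-dihydroxy-2-(2,4-dihydroxyphenyl)-5-methoxy-4H-chromen-4-one (5-O-methylmorin) | O=c1c(O)c(-c2ccc(O)cc2O)oc2cc(O)cc(OC)c12 | intermediate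
5 | 3,7-dihydroxy-2-(2,4-dihydroxyphenyl)-5-methoxy-4-oxo-4H-chromene-8-carbaldehyde | O=Cc1c(O)cc(OC)c2c(=O)c(O)c(-c3ccc(O)cc3O)oc12 | intermediate
6 | 3,7,2',4'-tetrakis(tert-butyl carbonate) of 5 | O=Cc1c(OC(=O)OC(C)(C)C)cc(OC)c2c(=O)c(OC(=O)OC(C)(C)C)c(-c3ccc(OC(=O)OC(C)(C)C)cc3OC(=O)OC(C)(C)C)oc12 | intermediate
7 | propargyl alcohol | C#CCO | starting material
8 | prenyl chloride (1-chloro-3-methylbut-2-ene) | CC(C)=CCCl | starting material
9 | (E)-alkenylalane, dimethylaluminium alkoxide of 3-(dimethylalumanyl)-2-methylprop-2-en-1-ol (Al cis to CH3) | C[Al](C)/C=C(\C)CO[Al](C)C | intermediate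
10 | (2E)-2,6-dimethylhepta-2,5-dien-1-ol | CC(C)=CC/C=C(\C)CO | intermediate
11 | 2-[(2E)-2,6-dimethylhepta-2,5-dien-1-yl]-4,4,5,5-tetramethyl-1,3,2-dioxaborolane | CC(C)=CC/C=C(\C)CB1OC(C)(C)C(C)(C)O1 | intermediate
12 | O-(pinacolatoboryl) ether of 13, (1''S,2''S) | C=C(C)[C@H](CC=C(C)C)[C@H](OB1OC(C)(C)C(C)(C)O1)c1c(OC(=O)OC(C)(C)C)cc(OC)c2c(=O)c(OC(=O)OC(C)(C)C)c(-c3ccc(OC(=O)OC(C)(C)C)cc3OC(=O)OC(C)(C)C)oc12 | intermediate
13 | 8-[(1S,2S)-1-hydroxy-5-methyl-2-(prop-1-en-2-yl)hex-4-en-1-yl]-5-methoxyflavonol 3,7,2',4'-tetrakis(tert-butyl carbonate) (anti) | C=C(C)[C@H](CC=C(C)C)[C@H](O)c1c(OC(=O)OC(C)(C)C)cc(OC)c2c(=O)c(OC(=O)OC(C)(C)C)c(-c3ccc(OC(=O)OC(C)(C)C)cc3OC(=O)OC(C)(C)C)oc12 | intermediate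
14 | isomer of 13 with free 7-OH and the tert-butyl carbonate on the C1'' oxygen | C=C(C)[C@H](CC=C(C)C)[C@H](OC(=O)OC(C)(C)C)c1c(O)cc(OC)c2c(=O)c(OC(=O)OC(C)(C)C)c(-c3ccc(OC(=O)OC(C)(C)C)cc3OC(=O)OC(C)(C)C)oc12 | intermediate
15 | ring-A o-quinone methide (C7=O, C8=C1''), C2'' intact | C=C(C)[C@H](CC=C(C)C)C=C1C(=O)C=C(OC)C2=C1OC(c1ccc(OC(=O)OC(C)(C)C)cc1OC(=O)OC(C)(C)C)=C(OC(=O)OC(C)(C)C)C2=O | intermediate
16 | methylkushenol C 3,2',4'-tris(tert-butyl carbonate), (2''R) | C=C(C)[C@H](CC=C(C)C)Cc1c(O)cc(OC)c2c(=O)c(OC(=O)OC(C)(C)C)c(-c3ccc(OC(=O)OC(C)(C)C)cc3OC(=O)OC(C)(C)C)oc12 | intermediate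
17 | methylkushenol C, 3,7-dihydroxy-2-(2,4-dihydroxyphenyl)-5-methoxy-8-[(2R)-5-methyl-2-(prop-1-en-2-yl)hex-4-en-1-yl]-4H-chromen-4-one | C=C(C)[C@H](CC=C(C)C)Cc1c(O)cc(OC)c2c(=O)c(O)c(-c3ccc(O)cc3O)oc12 | target

Total step count: 9. Longest linear sequence: 7 (steps 1, 2, 3, 4, 5, 8, 9).

Steps most likely to fail

Step 8. The di-ortho-substituted aldehyde may react so slowly that the uncatalysed racemic background addition competes, or the catalyst pocket may give poor facial selectivity with so large an aryl group. The fallback changes the allyl donor from a Brønsted-acid-activated boronate to a Lewis-base-activated silane. It sets out from 10. MsCl/Et3N followed by LiCl in THF should give (E)-1-chloro-2,6-dimethylhepta-2,5-diene F1. HSiCl3, CuCl and i-Pr2NEt in Et2O should then give, with retention of regio- and stereochemistry, (E)-trichloro(2,6-dimethylhepta-2,5-dien-1-yl)silane F2. F2 is added to 6 with a chiral bisphosphoramide Lewis base in CH2Cl2/i-Pr2NEt at −78 °C. The addition runs through a closed hexacoordinate siliconate chair (E to anti) to the trichlorosilyl ether F3, which is hydrolysed on buffered work-up. The fallback returns to the route at 13.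

Step 4. The electrophilic attack may spread over C6 of ring A and C3'/C5' of ring B instead of going cleanly to C8. The fallback deactivates ring B and leaves the 7-OH as the only free phenol. It sets out from 4. Ac2O/pyridine should give 5-O-methylmorin 3,7,2',4'-tetraacetate F4. PhSH and imidazole in NMP should remove only the most activated 7-O-acetyl group (best phenoxide leaving group) to give 5-O-methylmorin 3,2',4'-triacetate F5. Duff formylation in TFA at 70 °C can then only occur ortho to the 7-OH and should give 8-formyl-5-O-methylmorin 3,2',4'-triacetate F6. K2CO3/MeOH under argon removes the acetates, and the fallback returns to the route at 5.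

Step 9. The o-quinone methide may tautomerise by loss of the doubly allylic C2''–H to a conjugated dienylphenol, which destroys the stereocentre. Alternatively, intermolecular cleavage of the 7-O-carbonate may outrun its shift and leave an inert salicyl alcohol. The fallback avoids the quinone methide altogether by a Barton–McCombie radical deoxygenation. It sets out from 13. 1,1'-Thiocarbonyldiimidazole and DMAP in 1,2-dichloroethane at 60 °C, without alkoxide formation, should give the C1''-O-(imidazol-1-ylthiocarbonyl) derivative F7. Bu3SnH/AIBN in toluene at 80 °C should give methylkushenol C 3,7,2',4'-tetrakis(tert-butyl carbonate) F8. K2CO3/MeOH under argon removes all four carbonates, and the fallback returns to the route at 17.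

Further compounds
F1 | step 8 | (E)-1-chloro-2,6-dimethylhepta-2,5-diene | CC(C)=CC/C=C(\C)CCl
F2 | step 8 | (E)-trichloro(2,6-dimethylhepta-2,5-dien-1-yl)silane | CC(C)=CC/C=C(\C)C[Si](Cl)(Cl)Cl
F3 | step 8 | O-trichlorosilyl ether of 13, (1''S,2''S) | C=C(C)[C@H](CC=C(C)C)[C@H](O[Si](Cl)(Cl)Cl)c1c(OC(=O)OC(C)(C)C)cc(OC)c2c(=O)c(OC(=O)OC(C)(C)C)c(-c3ccc(OC(=O)OC(C)(C)C)cc3OC(=O)OC(C)(C)C)oc12
F4 | step 4 | 5-O-methylmorin 3,7,2',4'-tetraacetate | COc1cc(OC(C)=O)cc2oc(-c3ccc(OC(C)=O)cc3OC(C)=O)c(OC(C)=O)c(=O)c12
F5 | step 4 | 5-O-methylmorin 3,2',4'-triacetate | COc1cc(O)cc2oc(-c3ccc(OC(C)=O)cc3OC(C)=O)c(OC(C)=O)c(=O)c12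
F6 | step 4 | 8-formyl-5-O-methylmorin 3,2',4'-triacetate | O=Cc1c(O)cc(OC)c2c(=O)c(OC(C)=O)c(-c3ccc(OC(C)=O)cc3OC(C)=O)oc12
F7 | step 9 | C1''-O-(imidazol-1-ylthiocarbonyl) derivative of 13, (1''S,2''S) | C=C(C)[C@H](CC=C(C)C)[C@H](OC(=S)n1ccnc1)c1c(OC(=O)OC(C)(C)C)cc(OC)c2c(=O)c(OC(=O)OC(C)(C)C)c(-c3ccc(OC(=O)OC(C)(C)C)cc3OC(=O)OC(C)(C)C)oc12
F8 | step 9 | methylkushenol C 3,7,2',4'-tetrakis(tert-butyl carbonate), (2''R) | C=C(C)[C@H](CC=C(C)C)Cc1c(OC(=O)OC(C)(C)C)cc(OC)c2c(=O)c(OC(=O)OC(C)(C)C)c(-c3ccc(OC(=O)OC(C)(C)C)cc3OC(=O)OC(C)(C)C)oc12
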